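A plain one-way coupling, in which partner went to substrate and nowhere else, cannot have given these runs. We show this by following one substrate molecule through each run, then reckon the flask from the same figure.

| setting | dusk | autumn | noon | flask |
|---|---|---|---|---|
| substrate | 0.034 M | 0.075 M | 0.050 M | 0.050 M |
| coupling partner | 0.075 M | 0.075 M | 0.037 M | 0.0750 M |
| remark | run made earlier | run made earlier | run made earlier |  |
| time |  |  |  | 30 h |

| run | time / h | single product / % | substrate / % |
|---|---|---|---|
| dusk | 6.00 | 16.5 | 82.4 |
| dusk | 12.0 | 27.2 | 72.5 |
| dusk | 20.0 | 31.7 | 61.4 |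
| dusk | 25.0 | 35.5 | 57.0 |
| autumn | 3.00 | 9.9 | 92.1 |
| autumn | 8.00 | 19.0 | 78.8 |
| autumn | 15.0 | 27.9 | 70.4 |
| autumn | 25.0 | 34.3 | 63.6 |
| noon | 3.00 | 4.4 | 96.2 |
| noon | 8.00 | 10.5 | 87.1 |
| noon | 15.0 | 17.4 | 82.9 |
| noon | 25.0 | 22.5 | 75.2 |

(readings scatter by 1 percentage point)

* amount of single product in percent of the substrate charged, at 1.5 h, 8.0 h and 30 h

At the start of the autumn run 0.0348 h⁻¹ of the substrate present reacts each hour, and this figure, the hourly chance of one molecule (the pseudo-first-order constant), is what we follow. Noon, with 0.493 of that partner charge, starts at 0.0150 h⁻¹, which is 0.431 of that chance, so as a reading the chance follows the partner.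

Late in dusk the substrate readings give 0.0149 h⁻¹, a fall by the factor 0.428. Late in autumn they give 0.0102 h⁻¹. Partner paid out one for one to substrate in dusk accounts for a factor of 0.805, which leaves a further 0.532 that these runs do not name.

The end depends on the accumulated chance, the minus logarithm of the substrate fraction. At 25.0 h it reads 0.562 in dusk and 0.453 in autumn. The flask has their partner charge and a substrate charge between theirs, so we take the mean and add the mean late chance for the last 5.00 h, which gives 0.570. Substrate left is then 56.6%, and taking off the mean balance gap of 4.8 percentage points leaves 38.6% of single product at 30 h. The start chance gives 5.08% at 1.5 h, and at 8.0 h we expect about 20.1%, near autumn's 19.0%.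

The forecast gave 4.9%, 20% and 40%, slightly above ours at the end, holding that “The slowdown follows clock time”. The flask gives 5.14%, 19.8% and 36.8%.

    substrate + coupling partner → single product + released group (k = 0.500 M⁻¹ h⁻¹)
    coupling partner + single product → double product + released group (k = 0.304 M⁻¹ h⁻¹)
    coupling partner + tris adduct → tetra adduct + released group (k = 0.296 M⁻¹ h⁻¹)
    2 coupling partner → homo dimer (k = 0.260 M⁻¹ h⁻¹)
    coupling partner + double product → tris adduct + released group (k = 0.0446 M⁻¹ h⁻¹)

In the flask the half-life of substrate by the first step is 29 h at 8.52 h and 66 h at 30.0 h, an hourly chance of 0.0236 h⁻¹ and then 0.0105 h⁻¹, which is 0.302 of our start value, while single product is made 6.20 times faster than used up at the earlier time and 2.47 times at the later. That later chance on the 55% of substrate left, with the used-up part taken off, is a net 10.5% of the charge per 30 h at that pace, and the flask run on to 2.50 d holds 42.4%, a gain of 5.6 points.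

The readings were computed for an exercise; the scatter is artificial.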